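Atom labels used throughout: the lactone half carries eudesmane numbers C1–C15 (C11 is the spiro carbon, C12 the lactone carbonyl, C13 the CH2 next to C11). The decalin half carries primed numbers (C4' bears the methylene C15', C10' the angular methyl, C7' the three-carbon unit C11', C12', C13').

## Analysis of the target

The molecule is a C30 dimer of two eudesmane-type units. One is an intact alantolactone skeleton: cyclohexane ring A, cyclohexene ring B with C5=C6, and a γ-lactone cis-fused at C7/C8. The other is an exo-methylene decalin. They are joined through a 3,4-dihydro-2H-pyran made of O, C11 (spiro, also the lactone α-carbon), C13, C13', C11' and C12'.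

There are eight stereocentres: C4, C7, C8, C10 and the spiro C11 in the lactone half, and C5', C7' and C10' in the decalin. In the lactone half the pyran oxygen on C11 lies on the α face, syn to H-7, which is the convex face of the cis-fused lactone. In the decalin the C10' methyl, H-5' and the C7' substituent are all cis, so its two rings are cis-fused.

Sensitive groups are the cyclic enol ether C11'=C12'–O (acid), the exocyclic C4'=C15' alkene (isomerisation), the lactone, and C5' for as long as C4' is a carbonyl (epimerisation).

The difficulty is threefold: the quaternary C10' next to a cis ring fusion, the C7' centre placed 1,4 to C10' with nothing nearby to relay stereochemistry, and the oxygen-bearing spiro centre C11 that joins two halves with no stereochemical communication.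

The route rests on two structural features. First, C4' is bonded to C5', which is bonded to the quaternary C10'. A ketone at C4' therefore makes C10' the β-carbon and C5' the α-carbon of a cyclohexenone, so ring B of the decalin (C5'–C6'–C7'–C8'–C9'–C10') can be annulated by conjugate addition at C10' followed by enolate alkylation at C5'. Second, the dihydropyran is the formal [4+2] adduct of the C11=C13 methylene of alantolactone and a C13'=C11'–C12'=O enal.

## Retrosynthetic reasoning

**Union of the halves.** Target 22 is cut at O–C11 and C13–C13'. This retro-hetero-Diels–Alder step gives enal 20 and alantolactone 21, which is a commercial natural product carrying C4, C7, C8 and C10 already. The forward cycloaddition has to put oxygen on C11 (not C13) and approach the α face of the lactone. Both follow the normal behaviour of enal heterodienes toward acrylate-type dienophiles and of cis-fused methylene lactones. The cut removes one ring, two bonds and the spiro centre in a single step with no protecting groups.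

**Adjusting the decalin.** Enal 20 is traced through alcohol 19, silyl ether 18, ketone 17 and hydroxy ketone 16 to the isopropenyl decalone 15. The enal comes from the isopropenyl methyl by allylic hydroxylation and oxidation. The C4' methylene comes from the ketone by a non-basic methylenation. The order matters: the allylic hydroxylation is done while C4' is still a carbonyl, because a C4'=C15' alkene would compete for the oxidant. The methylenation is done with the hydroxyl masked and without base, because C5' is epimerisable.

**Key disconnection.** Decalone 15 is cut at C9'–C10' and C5'–C6'. This gives the flat, achiral enone 13 and the four-carbon chloro-Grignard reagent 12, which already carries C7'. No other cut through ring B lets one carbonyl direct both bonds. The forward step must add the alkyl group to one face of C3 of 13 under catalyst control and then use the resulting enolate 14 to close ring B. One ring, two C–C bonds and two stereocentres (C10', C5') are gained, and the ketone is left exactly where the methylene is needed.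

**The reagent.** Grignard reagent 12 comes from bromide 11 by magnesium insertion, which leaves the C–Cl bond for the later ring closure. Bromide 11 is reached from alcohol 10, which comes from chloro ester 9 and hydroxy ester 8. The two arms on C7' are told apart by their oxidation levels in 8 (alcohol against ester), so no selective reaction between two like groups is needed.

**The stereocentre C7'.** Hydroxy ester 8 comes from imide 7 by reductive removal of the auxiliary. Imide 7 is cut at the C7'–C8' bond into the senecioyl imide 4 and bromoacetate 5. This is a deconjugative auxiliary-controlled alkylation: the isopropenyl group arises from the dienolate of 4 and the arm enters at the α-carbon. The arm must place exactly two carbons between C7' and magnesium. An allyl group carried through hydroboration would place three and lead to a seven-membered ring, so the arm is brought in as an acetate unit from 5. Imide 4 comes from acid 1 and auxiliary 2.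

## Alternatives that were turned down

**Alternative 1: allenic hetero-Pauson–Khand reaction for the lactone half.**
- Disconnection: C7–C8, C11–C12 and C12–O of the lactone half, back to the vinylallene aldehyde A2 and carbon monoxide.
- Forward key step: Mo(CO)6 with DMSO couples the aldehyde carbon C8, the allene bond C7=C11 and CO to give alantolactone (A1).
- For it: three bonds, ring B and the methylene lactone in one operation. On bonds per step it is stronger than the chosen key step, and it would open the lactone half to analogues.
- Against it: A1 is identical with 21, which can be bought. The step creates C7 and C8 next to the quaternary C10 with no clear bias for the required cis-lactone on the β face. The aldehyde variant of this cyclocarbonylation needs stoichiometric molybdenum. A2, with a Z-configured exocyclic alkene, an allene and two stereocentres, needs its own multistep synthesis.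
- Comparison: the hard half of the target, the cis decalin, is left untouched, so enal 20 would still have to be made. The chosen strategy spends its key step on the half that cannot be purchased.

**Alternative 2: intramolecular Diels–Alder reaction of a Z-diene for the decalin.**
- Disconnection: C5'–C10' and C6'–C7', back to the acyclic trienone A4.
- Forward key step: Me2AlCl or a chiral Lewis acid such as (BINOLate)TiCl2 activates the vinyl ketone, which adds across the diene to give the cis-fused octalone ketal A3.
- For it: both decalin rings, two bonds and three stereocentres (C5', C7', C10') arise at once from an open chain. In complexity gained per step this is stronger than the chosen annulation, which closes only one ring.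
- Against it: all absolute configuration would rest on a chiral Lewis acid bound to a single carbonyl lone pair, a weak basis for facial control; with Me2AlCl the product is racemic. The diene needs a Z-trisubstituted C10'=C9' bond, and such dienes react sluggishly and are prone to 1,5-hydrogen shifts. C10' becomes quaternary in the cycloaddition, which slows it further. The C7'/C5' relation depends on endo/exo preference.
- Comparison: after the cycloaddition the C8'=C9' alkene must be hydrogenated, and the ketal must be converted into the acrolein unit by methylenation and allylic oxidation, so the tail is longer than from 15. The chosen strategy instead takes C7' from an auxiliary of known behaviour, sets C10' with a catalyst whose errors appear as a separable diastereomer, and fixes C5' by geometry.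

**Alternative 3: ring-closing metathesis, then allyl-to-enol-ether migration.**
- Disconnection: the C13'=C11' bond of the spiro 3,6-dihydro-2H-pyran A5, back to the metathesis diene A6. In A6, C11 of the lactone carries an allyl group and a tertiary ether to the 2-decalinylallyl unit.
- Forward key step: (H2IMes)(PCy3)Cl2Ru=CHPh closes the six-membered oxacycle; the ring alkene is then moved into conjugation with oxygen.
- For it: the spiro centre is set by stepwise enolate chemistry before the ring forms, so it does not depend on the regio- and facial selectivity of a cycloaddition. Six-ring metathesis with one 1,1-disubstituted partner is dependable. On predictability of the ring closure it is stronger than the thermal cycloaddition used here.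
- Against it: A6 needs a tertiary α-alkoxy lactone, and etherifying a tertiary α-hydroxy lactone with a hindered allylic electrophile is difficult. The final alkene migration must act on the ring alkene alone, while the isomerisation-prone C4'=C15' methylene and C5=C6 stay put. The union takes at least four steps instead of one.
- Comparison: this alternative says nothing about the decalin, which must still be built. The chosen strategy builds the decalin in its key step and joins the halves in one atom-economical operation, and its fallback for the union keeps a stepwise logic in reserve.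

Key step: step 8

Assumption: the chiral carbene precursor in step 8 is used as the antipode that delivers the alkyl group to the Re face of C3 of enone 13; both antipodes of this ligand class are accessible from the corresponding amino alcohol.

## Route

Step 1
Reactants: 1 3-methylbut-2-enoic acid; 2 (4R)-4-benzyl-1,3-oxazolidin-2-one
Product: 4 (4R)-4-benzyl-3-(3-methylbut-2-enoyl)-1,3-oxazolidin-2-one, via 3-methylbut-2-enoic pivalic anhydride 3 (not isolated)
Conditions: t-BuCOCl, Et3N, THF, −20 °C; then LiCl, 2, −20 °C → rt
Reagents that add atoms: none
Why: Mixed-anhydride N-acylation of an oxazolidinone with LiCl/Et3N acyl transfer is routine for enoic acids and avoids a strong base that could deconjugate the acyl group; no stereocentre is formed.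

Step 2
Reactants: 4 (4R)-4-benzyl-3-(3-methylbut-2-enoyl)-1,3-oxazolidin-2-one; 5 tert-butyl bromoacetate
Product: 7 tert-butyl (3R)-3-[(4R)-4-benzyl-2-oxo-1,3-oxazolidine-3-carbonyl]-4-methylpent-4-enoate, via sodium (Z)-dienolate 6 (not isolated)
Conditions: NaN(SiMe3)2, THF, −78 °C; then 5, −78 → −50 °C; AcOH quench at −78 °C
Reagents that add atoms: none
Why: Deconjugative Evans auxiliary alkylation: γ-deprotonation of the s-cis enoyl imide gives the chelated (Z)-dienolate 6, which alkylates at the α-carbon with the activated bromide; the benzyl group of the (4R)-auxiliary blocks one face, so the acetate arm enters anti to it and sets C7' as (R) (the (4S)-auxiliary would give the antipode). Low temperature and an acidic quench should keep the doubly activated α-hydrogen of 7 from epimerising or the alkene from returning to conjugation.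

Step 3
Reactants: 7 tert-butyl (3R)-3-[(4R)-4-benzyl-2-oxo-1,3-oxazolidine-3-carbonyl]-4-methylpent-4-enoate
Product: 8 tert-butyl (3R)-3-(hydroxymethyl)-4-methylpent-4-enoate
Conditions: LiBH4, MeOH (1 equiv), Et2O, 0 °C
Reagents that add atoms: none
Why: Reductive auxiliary removal: LiBH4 with one equivalent of MeOH reduces the exocyclic imide carbonyl chemoselectively and should leave the hindered tert-butyl ester and the alkene; C7' is not touched and the auxiliary is recovered.

Step 4
Reactants: 8 tert-butyl (3R)-3-(hydroxymethyl)-4-methylpent-4-enoate
Product: 9 tert-butyl (3R)-3-(chloromethyl)-4-methylpent-4-enoate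
Conditions: PPh3, N-chlorosuccinimide, CH2Cl2, 0 °C → rt
Reagents that add atoms: N-chlorosuccinimide, O=C1CCC(=O)N1Cl
Why: Appel-type chlorination through the alkoxyphosphonium salt; SN2 displacement at the primary carbon under neutral conditions leaves the stereocentre, ester and alkene intact, and the low temperature disfavours lactonisation by ester participation.

Step 5
Reactants: 9 tert-butyl (3R)-3-(chloromethyl)-4-methylpent-4-enoate
Product: 10 (3R)-3-(chloromethyl)-4-methylpent-4-en-1-ol
Conditions: i-Bu2AlH (3 equiv), CH2Cl2, −78 → 0 °C; aq. KNa tartrate
Reagents that add atoms: none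
Why: Ester reduction with i-Bu2AlH gives the primary alcohol without touching the primary alkyl chloride or the alkene; the two arms on C7' are now CH2Cl and CH2CH2OH.

Step 6
Reactants: 10 (3R)-3-(chloromethyl)-4-methylpent-4-en-1-ol
Product: 11 (3R)-5-bromo-3-(chloromethyl)-2-methylpent-1-ene
Conditions: CBr4, PPh3, CH2Cl2, 0 °C
Reagents that add atoms: carbon tetrabromide, BrC(Br)(Br)Br
Why: Appel bromination of the unhindered primary alcohol; the bromide will insert magnesium far faster than the β-branched chloride.

Step 7
Reactants: 11 (3R)-5-bromo-3-(chloromethyl)-2-methylpent-1-ene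
Product: 12 [(3R)-3-(chloromethyl)-4-methylpent-4-en-1-yl]magnesium bromide (Et2O solution, titrated, used at once)
Conditions: Mg turnings (activated with BrCH2CH2Br), Et2O, 25–30 °C
Reagents that add atoms: magnesium, [Mg]
Why: Grignard formation by direct insertion into the C–Br bond; primary alkyl chlorides are inert to magnesium in Et2O at this temperature and four-membered ring closure of a 4-chlorobutylmagnesium halide is slow, so the reagent should be stable enough to titrate and use directly; C7' is untouched.

Step 8
Reactants: 13 3-methylcyclohex-2-en-1-one; 12 [(3R)-3-(chloromethyl)-4-methylpent-4-en-1-yl]magnesium bromide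
Product: 15 (4aS,7S,8aR)-4a-methyl-7-(prop-1-en-2-yl)octahydronaphthalen-1(2H)-one, via bromomagnesium enolate 14 (not isolated)
Conditions: Cu(OTf)2 (4 mol %), chiral 1-mesityl-3-(1-hydroxy-3,3-dimethylbutan-2-yl)imidazolinium PF6 salt (5 mol %), Et2O, −30 → 0 °C; then THF, HMPA, 0 → 45 °C; cold pH 7 phosphate buffer
Reagents that add atoms: none
Why: The Grignard reagent deprotonates the imidazolinium salt and transmetalates to copper, giving a carbene-bound alkylcopper (monovalent copper) that π-complexes enone 13, adds at C3 and reductively eliminates to form C9'–C10'; the closest known reaction type is the copper–carbene-catalysed asymmetric conjugate addition of primary alkyl Grignard reagents to 3-methylcyclohex-2-enone, which builds all-carbon quaternary centres. The C10' configuration (S) is set by the ligand, which must deliver the alkyl group to the Re face of C3; the C7' centre of 12 is four bonds from the reacting carbon and should not interfere, and because 12 is enantiopure a facial error appears as a separable diastereomer, not as loss of enantiopurity. The addition leaves the regiodefined enolate 14 (C4'=C5'), which should be inert to the β-branched primary chloride in Et2O at 0 °C. THF and HMPA break up the enolate aggregates, and on warming C5' displaces chloride at C6' in a 6-(enolexo)-exo-tet closure of ring B, as in known conjugate addition–cycloalkylation annulations with ω-chloroalkyl organometallics. Attack on the enolate must be perpendicular to its plane and a four-atom tether from C10' can reach only the lobe on its own face, so the ring fusion is cis by geometry (C5' R); the chair-like transition state holds the C7' isopropenyl group axial, syn to hydrogens only, which costs rate but not selectivity, and the product relaxes to the conformer with that group equatorial. The step needs 1,4- over 1,2-addition (catalyst, Et2O, low temperature), C- over O-alkylation and C5' over C3' alkylation (only the C5' enolate is formed and the other modes would need eight-membered rings), and survival of the C–Cl bond until the enolate exists (it resists both magnesium and copper). A cold neutral quench keeps the epimerisable C5' of 15 away from base.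

Step 9
Reactants: 15 (4aS,7S,8aR)-4a-methyl-7-(prop-1-en-2-yl)octahydronaphthalen-1(2H)-one
Product: 16 (4aS,7S,8aR)-7-(3-hydroxyprop-1-en-2-yl)-4a-methyloctahydronaphthalen-1(2H)-one
Conditions: SeO2 (0.3 equiv), t-BuOOH, CH2Cl2, 0 °C → rt
Reagents that add atoms: selenium dioxide, O=[Se]=O (oxygen carrier); tert-butyl hydroperoxide, CC(C)(C)OO (net oxygen source)
Why: Catalytic SeO2 allylic hydroxylation (ene reaction, then [2,3]-sigmatropic shift) of a 1,1-disubstituted alkene; the methyl hydrogens should be taken in preference to the hindered tertiary C7'–H, whose removal would need a tetrasubstituted alkene. Running it while C4' is still a ketone avoids competition from the later C4'=C15' alkene, and the near-neutral conditions should leave C5' unepimerised.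

Step 10
Reactants: 16 (4aS,7S,8aR)-7-(3-hydroxyprop-1-en-2-yl)-4a-methyloctahydronaphthalen-1(2H)-one
Product: 17 (4aS,7S,8aR)-7-[3-(tert-butyldimethylsilyloxy)prop-1-en-2-yl]-4a-methyloctahydronaphthalen-1(2H)-one
Conditions: t-BuMe2SiCl, imidazole, CH2Cl2, 0 °C → rt
Reagents that add atoms: tert-butyldimethylsilyl chloride, CC(C)(C)[Si](C)(C)Cl
Why: Standard imidazole-promoted silylation of a primary allylic alcohol, to keep the hydroxyl away from the reducing titanium reagent of the next step; imidazole is too weak a base to epimerise C5'.

Step 11
Reactants: 17 (4aS,7S,8aR)-7-[3-(tert-butyldimethylsilyloxy)prop-1-en-2-yl]-4a-methyloctahydronaphthalen-1(2H)-one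
Product: 18 tert-butyldimethyl({2-[(2S,4aS,8aS)-4a-methyl-8-methylidenedecahydronaphthalen-2-yl]prop-2-en-1-yl}oxy)silane
Conditions: Zn, CH2Br2, TiCl4, THF, −40 → 5 °C (reagent); then 17, CH2Cl2, rt; aq. NaHCO3
Reagents that add atoms: dibromomethane, BrCBr
Why: Takai–Lombardo methylenation: the zinc–titanium gem-dimetallic reagent is non-basic and is known to methylenate hindered, enolisable ketones without α-epimerisation, which a phosphorus ylide would risk at C5'; the silyl ether and the 1,1-disubstituted alkene should be inert. The C5' descriptor changes to S only because the priorities change.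

Step 12
Reactants: 18 tert-butyldimethyl({2-[(2S,4aS,8aS)-4a-methyl-8-methylidenedecahydronaphthalen-2-yl]prop-2-en-1-yl}oxy)silane
Product: 19 2-[(2S,4aS,8aS)-4a-methyl-8-methylidenedecahydronaphthalen-2-yl]prop-2-en-1-ol
Conditions: Bu4NF, THF, 0 °C → rt
Reagents that add atoms: none
Why: Fluoride cleavage of the silyl ether; nothing in 18 is sensitive to base or fluoride now that C4' is no longer a carbonyl.

Step 13
Reactants: 19 2-[(2S,4aS,8aS)-4a-methyl-8-methylidenedecahydronaphthalen-2-yl]prop-2-en-1-ol
Product: 20 2-[(2S,4aS,8aS)-4a-methyl-8-methylidenedecahydronaphthalen-2-yl]prop-2-enal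
Conditions: MnO2 (excess), CH2Cl2, rt; filter, use at once
Reagents that add atoms: none
Why: MnO2 oxidises allylic alcohols selectively to enals under neutral heterogeneous conditions and should not touch the isolated C4'=C15' alkene; the 2-substituted acrolein is carried on directly because it polymerises and dimerises on standing.

Step 14
Reactants: 20 2-[(2S,4aS,8aS)-4a-methyl-8-methylidenedecahydronaphthalen-2-yl]prop-2-enal; 21 alantolactone
Product: 22 the target, whose C11 is the spiro C2 of a 3,4-dihydro-2H-pyran (C11 R, ring oxygen on the α face syn to H-7) that bears the (2S,4aS,8aS)-4a-methyl-8-methylidenedecahydronaphthalen-2-yl group at C5 of the pyran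
Conditions: neat in molten 21 (4 equiv), 2,6-di-tert-butyl-4-methylphenol (cat.), 110–120 °C, sealed tube; chromatography on Et3N-deactivated silica
Reagents that add atoms: none
Why: Thermal hetero-Diels–Alder reaction of the 1-oxadiene C13'=C11'–C12'=O with the C11=C13 methylene of 21, of the acrolein-dimerisation type: oxygen bonds to the α-carbon C11 and C13' to C13, because the asynchronous transition state leads with the C13–C13' bond and places the developing charge or spin at C11 next to the lactone carbonyl. The diene should approach the convex α face of the cis-fused lactone, syn to H-7 and away from ring B and the C10 methyl, which sets C11 as (R); no other stereocentre is formed. Excess 21 and a radical inhibitor suppress self-dimerisation and polymerisation of 20.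

## Compound list

1 | 3-methylbut-2-enoic acid | CC(C)=CC(=O)O | starting material
2 | (4R)-4-benzyl-1,3-oxazolidin-2-one | O=C1OC[C@@H](Cc2ccccc2)N1 | starting material
3 | 3-methylbut-2-enoic pivalic anhydride | CC(C)=CC(=O)OC(=O)C(C)(C)C | intermediate
4 | (4R)-4-benzyl-3-(3-methylbut-2-enoyl)-1,3-oxazolidin-2-one | CC(C)=CC(=O)N1C(=O)OC[C@H]1Cc1ccccc1 | intermediate
5 | tert-butyl bromoacetate | BrCC(=O)OC(C)(C)C | starting material
6 | sodium (Z)-dienolate of imide 4 (sodium (1Z)-1-[(4R)-4-benzyl-2-oxo-1,3-oxazolidin-3-yl]-3-methylbuta-1,3-dien-1-olate) | C=C(C)/C=C(\[O-])N1C(=O)OC[C@H]1Cc1ccccc1.[Na+] | intermediate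
7 | tert-butyl (3R)-3-[(4R)-4-benzyl-2-oxo-1,3-oxazolidine-3-carbonyl]-4-methylpent-4-enoate | CC(=C)[C@@H](CC(=O)OC(C)(C)C)C(=O)N1C(=O)OC[C@H]1Cc1ccccc1 | intermediate
8 | tert-butyl (3R)-3-(hydroxymethyl)-4-methylpent-4-enoate | OC[C@H](CC(=O)OC(C)(C)C)C(C)=C | intermediate
9 | tert-butyl (3R)-3-(chloromethyl)-4-methylpent-4-enoate | ClC[C@H](CC(=O)OC(C)(C)C)C(C)=C | intermediate
10 | (3R)-3-(chloromethyl)-4-methylpent-4-en-1-ol | ClC[C@H](CCO)C(C)=C | intermediate
11 | (3R)-5-bromo-3-(chloromethyl)-2-methylpent-1-ene | ClC[C@H](CCBr)C(C)=C | intermediate
12 | [(3R)-3-(chloromethyl)-4-methylpent-4-en-1-yl]magnesium bromide | ClC[C@H](CC[Mg]Br)C(C)=C | intermediate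
13 | 3-methylcyclohex-2-en-1-one | CC1=CC(=O)CCC1 | starting material
14 | bromomagnesium (3S)-3-[(3R)-3-(chloromethyl)-4-methylpent-4-en-1-yl]-3-methylcyclohex-1-en-1-olate | C[C@@]1(CC[C@@H](CCl)C(C)=C)CCCC(O[Mg]Br)=C1 | intermediate
15 | (4aS,7S,8aR)-4a-methyl-7-(prop-1-en-2-yl)octahydronaphthalen-1(2H)-one (cis-fused; methyl, H-8a and isopropenyl all cis) | O=C1CCC[C@@]2(C)CC[C@H](C(C)=C)C[C@@H]12 | intermediate
16 | (4aS,7S,8aR)-7-(3-hydroxyprop-1-en-2-yl)-4a-methyloctahydronaphthalen-1(2H)-one | O=C1CCC[C@@]2(C)CC[C@H](C(=C)CO)C[C@@H]12 | intermediate
17 | (4aS,7S,8aR)-7-[3-(tert-butyldimethylsilyloxy)prop-1-en-2-yl]-4a-methyloctahydronaphthalen-1(2H)-one | O=C1CCC[C@@]2(C)CC[C@H](C(=C)CO[Si](C)(C)C(C)(C)C)C[C@@H]12 | intermediate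
18 | tert-butyldimethyl({2-[(2S,4aS,8aS)-4a-methyl-8-methylidenedecahydronaphthalen-2-yl]prop-2-en-1-yl}oxy)silane | C=C1CCC[C@@]2(C)CC[C@H](C(=C)CO[Si](C)(C)C(C)(C)C)C[C@@H]12 | intermediate
19 | 2-[(2S,4aS,8aS)-4a-methyl-8-methylidenedecahydronaphthalen-2-yl]prop-2-en-1-ol | C=C1CCC[C@@]2(C)CC[C@H](C(=C)CO)C[C@@H]12 | intermediate
20 | 2-[(2S,4aS,8aS)-4a-methyl-8-methylidenedecahydronaphthalen-2-yl]prop-2-enal | C=C1CCC[C@@]2(C)CC[C@H](C(=C)C=O)C[C@@H]12 | intermediate
21 | alantolactone, (3aR,5S,8aR,9aR)-5,8a-dimethyl-3-methylidene-3a,5,6,7,8,8a,9,9a-octahydronaphtho[2,3-b]furan-2(3H)-one | C=C1C(=O)O[C@@H]2C[C@@]3(C)CCC[C@H](C)C3=C[C@@H]21 | starting material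
22 | target, with C11 R (pyran oxygen α, syn to H-7) and the (2S,4aS,8aS)-4a-methyl-8-methylidenedecahydronaphthalen-2-yl group on C5 of the pyran | C=C1CCC[C@@]2(C)CC[C@H](C3=CO[C@@]4(CC3)C(=O)O[C@@H]3C[C@@]5(C)CCC[C@H](C)C5=C[C@@H]34)C[C@@H]12 | target

## Step count and risk

Total step count: 14. Longest linear sequence: 14 steps (1 → 22); compounds 2, 5, 13 and 21 enter as purchased materials.

**Step 8 (key step).**
- What may go wrong: slow ring closure is the most likely failure. The bromomagnesium enolate is a poor nucleophile toward a β-branched primary chloride, and the chair transition state carries an axial isopropenyl group. Proton transfer can then quench the enolate before C5'–C6' forms, leaving the uncyclised chloro ketone. A second risk is reduced facial selectivity of the copper–carbene catalyst with this functionalised Grignard reagent, which would lower the diastereomer ratio at C10'.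
- Fallback: the two events are separated. The fallback sets out from 12 and 13 and comes back at 15. The conjugate addition is run as before and the enolate is trapped with Me3SiCl/Et3N to give the regiodefined silyl enol ether {[(3S)-3-[(3R)-3-(chloromethyl)-4-methylpent-4-en-1-yl]-3-methylcyclohex-1-en-1-yl]oxy}trimethylsilane F1. F1 can be purified, and the C10' diastereomers separated if needed. MeLi in THF then regenerates the more reactive lithium enolate at the same position, and HMPA and warming close ring B to 15 under the same geometric constraint.

**Step 14.**
- What may go wrong: self-dimerisation and polymerisation of the 2-substituted acrolein may outrun the cross-cycloaddition, since the enal is itself a dienophile of the same type as the lactone. Attack on the β face of the lactone would give the C11 epimer.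
- Fallback: the pyran is built stepwise. The fallback sets out from 21 and 20 and comes back at 22. Nucleophilic epoxidation of the methylene lactone (t-BuOOH, DBU; Weitz–Scheffer type, which spares C5=C6) should give 11α,13-epoxy-11,13-dihydroalantolactone F2, with the oxygen delivered to the convex face. MgI2 opens the epoxide at the primary carbon to 11α-hydroxy-13-iodo-11,13-dihydroalantolactone F3. A tin-hydride Giese addition (Bu3SnH, azobisisobutyronitrile, slow addition) of the C13 radical to the β-carbon C13' of 20 gives the δ-hydroxy aldehyde 3-(11α-hydroxy-11,13-dihydroalantolacton-13-yl)-2-[(2S,4aS,8aS)-4a-methyl-8-methylidenedecahydronaphthalen-2-yl]propanal F4, which exists mainly as its lactol. Mild dehydration (pyridinium p-toluenesulfonate, benzene, molecular sieves) forms the C11'=C12' enol ether of 22. Here C11 is fixed before the ring forms, and the C11' centre of F4 is lost on dehydration.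

**Step 9.**
- What may go wrong: hydrogen abstraction at the tertiary C7' instead of the methyl group, over-oxidation of the alcohol to the enal (which cannot simply be reduced back beside the ketone), or α-oxidation of the C4' ketone.
- Fallback: the fallback sets out from 15 and comes back at 19. Ene-type chlorination of the isopropenyl group with HOCl generated from Ca(OCl)2 and CO2 in CH2Cl2/water gives (4aS,7S,8aR)-7-(3-chloroprop-1-en-2-yl)-4a-methyloctahydronaphthalen-1(2H)-one F5. KOAc with 18-crown-6 in MeCN displaces chloride to give 2-[(2S,4aS,8aR)-4a-methyl-8-oxodecahydronaphthalen-2-yl]prop-2-en-1-yl acetate F6. Takai–Lombardo methylenation gives 2-[(2S,4aS,8aS)-4a-methyl-8-methylidenedecahydronaphthalen-2-yl]prop-2-en-1-yl acetate F7. K2CO3 in MeOH, which is harmless once C4' is no longer a carbonyl, releases 19.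

**Step 11.**
- What may go wrong: sluggish methylenation of the hindered C4' carbonyl next to the ring fusion, or Lewis-acid-induced epimerisation at C5' or loss of the silyl ether under titanium halide conditions.
- Fallback: a Peterson olefination replaces the direct carbonyl methylenation. The fallback sets out from 17 and comes back at 18. Me3SiCH2Li premixed with anhydrous CeCl3 (a weakly basic organocerium reagent suited to enolisable ketones) adds to C4' to give (4aS,7S,8aR)-7-[3-(tert-butyldimethylsilyloxy)prop-1-en-2-yl]-4a-methyl-1-[(trimethylsilyl)methyl]decahydronaphthalen-1-ol F8, whose carbinol configuration is inconsequential. KH in THF then effects syn-elimination to 18; C5' is no longer acidic at that stage.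

**Step 2.**
- What may go wrong: erosion of the diastereomer ratio, or epimerisation and re-conjugation of 7 by proton exchange with unreacted dienolate, since the α-hydrogen of 7 is flanked by the imide and the alkene. Competing γ-alkylation is a lesser risk.
- Fallback: resolution replaces auxiliary control. The fallback sets out from 1 and 5 and comes back at 8. The dianion of 1 (2 equiv LiN(i-Pr)2, THF, −78 °C) is alkylated at the α-carbon with 5 to give racemic 4-tert-butoxy-4-oxo-2-(prop-1-en-2-yl)butanoic acid F9. Crystallisation of its 1-phenylethylamine salt gives (2R)-4-tert-butoxy-4-oxo-2-(prop-1-en-2-yl)butanoic acid F10. Activation with i-BuOCOCl and N-methylmorpholine gives the isobutyl carbonic mixed anhydride F11, and NaBH4 in THF/water at 0 °C reduces it to 8 without touching the tert-butyl ester or the alkene.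

## Further compounds

F1 | step 8 | {[(3S)-3-[(3R)-3-(chloromethyl)-4-methylpent-4-en-1-yl]-3-methylcyclohex-1-en-1-yl]oxy}trimethylsilane | C[C@@]1(CC[C@@H](CCl)C(C)=C)CCCC(O[Si](C)(C)C)=C1
F2 | step 14 | 11α,13-epoxy-11,13-dihydroalantolactone (oxirane oxygen syn to H-7) | C1O[C@]12C(=O)O[C@@H]3C[C@@]4(C)CCC[C@H](C)C4=C[C@@H]32
F3 | step 14 | 11α-hydroxy-13-iodo-11,13-dihydroalantolactone | O[C@@]1(CI)C(=O)O[C@@H]2C[C@@]3(C)CCC[C@H](C)C3=C[C@@H]21
F4 | step 14 | 3-(11α-hydroxy-11,13-dihydroalantolacton-13-yl)-2-[(2S,4aS,8aS)-4a-methyl-8-methylidenedecahydronaphthalen-2-yl]propanal (C2 epimers, in equilibrium with the lactol) | C=C1CCC[C@@]2(C)CC[C@H](C(C=O)CC[C@]3(O)C(=O)O[C@@H]4C[C@@]5(C)CCC[C@H](C)C5=C[C@@H]43)C[C@@H]12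
F5 | step 9 | (4aS,7S,8aR)-7-(3-chloroprop-1-en-2-yl)-4a-methyloctahydronaphthalen-1(2H)-one | O=C1CCC[C@@]2(C)CC[C@H](C(=C)CCl)C[C@@H]12
F6 | step 9 | 2-[(2S,4aS,8aR)-4a-methyl-8-oxodecahydronaphthalen-2-yl]prop-2-en-1-yl acetate | O=C1CCC[C@@]2(C)CC[C@H](C(=C)COC(C)=O)C[C@@H]12
F7 | step 9 | 2-[(2S,4aS,8aS)-4a-methyl-8-methylidenedecahydronaphthalen-2-yl]prop-2-en-1-yl acetate | C=C1CCC[C@@]2(C)CC[C@H](C(=C)COC(C)=O)C[C@@H]12
F8 | step 11 | (4aS,7S,8aR)-7-[3-(tert-butyldimethylsilyloxy)prop-1-en-2-yl]-4a-methyl-1-[(trimethylsilyl)methyl]decahydronaphthalen-1-ol (C1 configuration undefined) | C[Si](C)(C)CC1(O)CCC[C@@]2(C)CC[C@H](C(=C)CO[Si](C)(C)C(C)(C)C)C[C@@H]12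
F9 | step 2 | racemic 4-tert-butoxy-4-oxo-2-(prop-1-en-2-yl)butanoic acid | OC(=O)C(CC(=O)OC(C)(C)C)C(C)=C
F10 | step 2 | (2R)-4-tert-butoxy-4-oxo-2-(prop-1-en-2-yl)butanoic acid | OC(=O)[C@H](CC(=O)OC(C)(C)C)C(C)=C
F11 | step 2 | isobutyl carbonic (2R)-4-tert-butoxy-4-oxo-2-(prop-1-en-2-yl)butanoic anhydride | CC(C)COC(=O)OC(=O)[C@H](CC(=O)OC(C)(C)C)C(C)=C
A1 | alternative 1 | alantolactone | C=C1C(=O)O[C@@H]2C[C@@]3(C)CCC[C@H](C)C3=C[C@@H]21
A2 | alternative 1 | 2-[(1R,2Z,3S)-2-(buta-2,3-dien-1-ylidene)-1,3-dimethylcyclohexyl]acetaldehyde | O=CC[C@@]1(C)CCC[C@H](C)/C1=C/C=C=C
A3 | alternative 2 | cis-fused octalone ketal, 4a-methyl-7-(2-methyl-1,3-dioxolan-2-yl)-3,4,4a,7,8,8a-hexahydronaphthalen-1(2H)-one with methyl, H-8a and the C7 substituent all cis | O=C1CCC[C@@]2(C)C=C[C@H](C3(C)OCCO3)C[C@@H]12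
A4 | alternative 2 | (7Z,9E)-7-methyl-10-(2-methyl-1,3-dioxolan-2-yl)deca-1,7,9-trien-3-one | C=CC(=O)CCC/C(C)=C\C=C\C1(C)OCCO1
A5 | alternative 3 | spiro 3,6-dihydro-2H-pyran isomer of the target (ring alkene C13'=C11') | C=C1CCC[C@@]2(C)CC[C@H](C3=CC[C@]4(OC3)C(=O)O[C@@H]5C[C@@]6(C)CCC[C@H](C)C6=C[C@@H]54)C[C@@H]12
A6 | alternative 3 | metathesis diene: 11,13-dihydroalantolactone with an allyl group on C13 and, on C11, the α-oriented 2-[(2S,4aS,8aS)-4a-methyl-8-methylidenedecahydronaphthalen-2-yl]prop-2-en-1-yloxy group | C=C1CCC[C@@]2(C)CC[C@H](C(=C)CO[C@@]3(CC=C)C(=O)O[C@@H]4C[C@@]5(C)CCC[C@H](C)C5=C[C@@H]43)C[C@@H]12
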